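## The problem

The target 27 is a 10βH-eremophilane: a cis-fused decalin whose quaternary C5 carries the C14 methyl group, with C4 (C15 methyl, cis to C14) and C3 (α-senecioate) on ring A and the C7 isopropenyl group, the C8 ketone and the C9 β-angelate on ring B. Eremophilane numbering is used throughout, β is the face of C14, and the SMILES is read as (3R,4R,5R,7R,9R,10S). Of the six stereocentres only C5 and C10 can never be corrected, so they must be set by C–C bond formation and then serve as the reference: C4, C7 and C9 each lie next to a carbonyl group at some stage, and C3 arises by reduction. In the chair–chair conformer with C14 axial on ring A, all four ring substituents of 27 are equatorial, so thermodynamic control is available, but only once a fixed centre has locked that conformer, because the flipped cis-decalin offers an all-equatorial arrangement for the opposite configurations at C4, C7 and C9. The same conformer places C14 syn-axial to the axial approach at C3, so a small hydride cannot be trusted to give the equatorial 3α-alcohol. The sensitive groups are the angelate (Z to E isomerisation to the tiglate), the β,γ-unsaturated ketone (base moves the isopropenyl double bond into conjugation with C8=O) and the α-acyloxy ketone; in addition, two secondary hydroxyl groups of similar hindrance must carry two different enoates. The feature that opens the structure is in ring B: an isopropenyl group on C7 next to an oxygenated C8 is the product pattern of a carbonyl-ene reaction between a C8 aldehyde, on a two-carbon arm at C10, and a prenyl group on C5, which closes ring B through C7–C8.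

## Retrosynthesis

27 to 24 and 25: the C9–O acyl bond is cut first. The angelate is the most fragile group, so it is introduced last and meets no further reagent. The forward step must acylate a hindered α-ketol without Z to E isomerisation and without base strong enough to conjugate the isopropenyl group.

24 to 22: the C9–O bond is cut, in the forward sense by oxidation of the C8 ketone enolate. Carrying the C9 oxygen through the ring closure would require a stereodefined α-oxygenated aldehyde, so C9 stays a methylene until ring B exists. The forward step needs kinetic enolisation towards C9 rather than C7 and attack on the β face.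

22 back to 16 (through 21, 20, 18 and 17): the senecioate C–O bond and the C3–H bond are cut. C3 is set by a dissolving-metal reduction of the C3 ketone, which gives the equatorial alcohol, and this is only possible while C8 is not a ketone. The reverse order (ring B first) would require reducing C3 beside an α-acyloxy C8 ketone, which is neither chemoselective nor stereoselective. Since acylation cannot distinguish the C3 and C8 hydroxyl groups, the C8 hydroxyl of 16 is silylated (17) before the reduction (18) and released after the esterification (20 to 21), then oxidised (22).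

16 to 15 to 14: after ketal hydrolysis, the C7–C8 bond is cut by a retro-ene step. Compared with cuts through the ring fusion, this one removes ring B, two stereocentres and the isopropenyl group in one operation and leaves a cyclohexane with three contiguous centres. The forward reaction needs an aldehyde that reacts before the ketal and a chair preference that places C7 correctly relative to C5 and C10.

14 to 13 to 11: the aldehyde comes from a tert-butyl ester by partial reduction, and the prenyl group from an allyl group by cross-metathesis with 12. Prenyl organometallics add with allylic transposition, so the allyl group is the practical precursor.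

11 to 9 and 10: the ketal C–O bonds are cut. The ketal protects C3 through the hydride and Lewis-acid steps, and the C2-symmetric diol 10 turns the racemic ketone into separable diastereomers, so the resolution costs no extra step and comes early.

9 to 7: the C5–C14 and C4–C15 bonds are cut, in the forward sense a methyl conjugate addition followed by methylation of the enolate. The C4 methyl group is deliberately the last substituent to arrive. If it were already present, a proton would arrive last on the same face and give the C4 epimer. C4 must be correct before ring B is closed, because it selects the chair used in the ene reaction and later anchors C7.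

7 to 4 and 5, and 4 to 1 and 2: the C5–C6 bond is cut by a Stork–Danheiser addition and transposition, and the C10–C9 bond by alkylation of the vinylogous ester 1 with 2. These two steps place the two arms on adjacent carbons and leave C3 at the ketone level.

## Roads not taken

Alternative 1: C6–C7 and C5–C10 are cut together. In the forward sense the open-chain trienone A1 (a 2-silyloxy-3-alkoxy diene tethered to an α-methyl enone) undergoes an intramolecular Diels–Alder reaction to the cis-fused octalin A2.
- Merits: both rings and the C5/C10 pair arise in one step from an achiral chain. Ring B arrives with C8 and C9 already oxygenated and differentiated, which would spare the late enolate hydroxylation; in this respect and in convergence this road is better.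
- Weak points: cis/trans selectivity is rarely high when such a cycloaddition builds a quaternary ring-fusion carbon, and the doubly oxygenated diene is hydrolytically fragile. Ring A arrives with its carbonyl on C4 and nothing on C3, so a carbonyl transposition and a C4 methylation next to the quaternary centre remain. C7 has no isopropenyl group, and absolute configuration would need an asymmetric catalyst for this particular cycloaddition.
- Comparison: the chosen plan offers a ring A with the correct oxidation pattern from step 1, a reliable trans-selective cuprate addition for C5/C10, and a ring closure that itself installs the isopropenyl group.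

Alternative 2: C5–C6 is formed by an anionic oxy-Cope rearrangement. The potassium alkoxide of the vinyl carbinol A3, a bicyclo[2.2.2]octenol derived from a masked ortho-quinone cycloadduct, undergoes the [3,3] shift (C5–C6 formed, C3–C8 broken) to give the cis-fused ketone A4.
- Merits: the shift is stereospecific, so the cis fusion, the quaternary C5 and both methyl groups are secure, and a C8 ketone and a C9 oxygen are present. The C4 problem, which costs the chosen plan an explicit control element, does not arise; on ring-fusion and methyl stereocontrol this road is better.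
- Weak points: A3 needs its vinyl group syn to the dimethyl-substituted bridge. A4 has a C3=C4 double bond whose conversion into the 3α-oxygen/4α-hydrogen pair needs a hydroboration that a C7 isopropenyl group would not survive. C9 arrives at the ketone level next to the C8 ketone and must be reduced selectively, and the isopropenyl group must still be added by enolate chemistry. The material is racemic unless the cycloaddition leading to A3 is made asymmetric.
- Comparison: the chosen plan needs fewer redox corrections on ring B and has the isopropenyl group in place, at the price of the protecting-group moves in steps 9 and 12.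

Alternative 3: C4–C5 and C1–C10 are cut. In the forward sense quinone A5 and silyloxydiene A6 combine in a Diels–Alder reaction across the methyl-substituted double bond to give the cis-fused endo adduct A7.
- Merits: two simple fragments, a secure cis fusion with the quaternary C5, and C3 at the ketone level. Catalytic asymmetric quinone cycloadditions would make the route enantioselective where the chosen plan resolves; in convergence and absolute stereocontrol this road is ahead.
- Weak points: the endo rule places the C4 methyl trans to C14, so C4 must be inverted through the C3 ketone. The required orientation joins a methine to the methylated quinone carbon against steric congestion. Ring B carries one oxygen too many (the C6 ketone must be removed), the C8 enol ether and C9 ketone must be reorganised into C8 ketone and C9 alcohol, and the isopropenyl group is still missing. This redox work on a base-sensitive ene-dione is longer than the sequence from 16 to 27.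
- Comparison: the chosen plan gives up convergence and asymmetric catalysis and gains a ring B that is formed already carrying the isopropenyl group and a single oxygen at C8.

Key step: step 7

## Route

Remark on the chemistry (assumption): electrophiles are taken to enter the C3–C4 enolate 8 on the face of C14, anti to the two side chains; step 3 rests on this, and its fallback covers the opposite outcome.

Remark: compounds 4 to 9 are racemic, and their SMILES show the enantiomer that leads to 27. From 11 onwards all compounds are single enantiomers.

Step 1
Reactants: 1 3-ethoxycyclohex-2-en-1-one; 2 tert-butyl bromoacetate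
Product: 4 tert-butyl 2-(4-ethoxy-2-oxocyclohex-3-en-1-yl)acetate (racemic), via lithium dienolate 3 (not isolated)
Conditions: LiN(i-Pr)2, THF, −78 °C; then 2, −78 → −20 °C
Reagents that add atoms: none
Why: Kinetic deprotonation of the vinylogous ester at the α′ carbon (C10) and SN2 alkylation of the lithium enolate, the first stage of a Stork–Danheiser sequence; the tert-butyl ester is chosen to resist the organometallic steps that follow, and C10 is formed as a racemate.

Step 2
Reactants: 4 tert-butyl 2-(4-ethoxy-2-oxocyclohex-3-en-1-yl)acetate; 5 allylmagnesium bromide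
Product: 7 tert-butyl 2-[4-oxo-2-(prop-2-en-1-yl)cyclohex-2-en-1-yl]acetate (racemic), via tertiary allylic carbinol 6 (not isolated)
Conditions: 5, THF, −78 → 0 °C; then 1 M HCl, 0 °C → rt
Reagents that add atoms: water, O
Why: 1,2-Addition of the Grignard reagent to the vinylogous ester carbonyl, then acid-promoted ionisation and hydrolysis of the enol ether (Stork–Danheiser transposition), should give the enone with the allyl group on C5 and C10 as its γ-carbon; at low temperature the hindered tert-butyl ester should be neither attacked nor lactonised.

Step 3
Reactants: 7 tert-butyl 2-[4-oxo-2-(prop-2-en-1-yl)cyclohex-2-en-1-yl]acetate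
Product: 9 tert-butyl 2-[(1R,2S,3R)-2,3-dimethyl-4-oxo-2-(prop-2-en-1-yl)cyclohexyl]acetate (racemic), via lithium enolate 8 (not isolated)
Conditions: Me2CuLi (from MeLi and CuI), Et2O, −40 → 0 °C; then MeI (excess), HMPA, −20 °C → rt
Reagents that add atoms: lithium dimethylcuprate, [Li+].C[Cu-]C; iodomethane, CI
Why: Cuprate 1,4-addition anti to the C10 side chain (axial attack on the half-chair with the γ-substituent pseudoaxial) should put C14 trans and the allyl group cis to the C10 arm. The regiodefined enolate is then C-methylated at C4 on the face of C14, because the two side chains cover the other face in either half-chair, which gives the cis-dimethyl array. Reaction types: conjugate addition and in situ enolate alkylation.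

Step 4
Reactants: 9 tert-butyl 2-[(1R,2S,3R)-2,3-dimethyl-4-oxo-2-(prop-2-en-1-yl)cyclohexyl]acetate (racemic); 10 (2R,3R)-butane-2,3-diol
Product: 11 tert-butyl 2-[(2R,3R,6R,7S,8R)-2,3,6,7-tetramethyl-7-(prop-2-en-1-yl)-1,4-dioxaspiro[4.5]decan-8-yl]acetate
Conditions: 10, i-PrOSiMe3, Me3SiOTf (cat.), CH2Cl2, −40 → 0 °C; chromatographic separation of the two diastereomeric ketals
Reagents that add atoms: none
Why: Silyl-triflate-catalysed ketalisation at low temperature should proceed without enolisation, so C4 is kept, and it protects C3 against the hydride and Lewis acid to come. The C2-symmetric diol converts the racemate into two diastereomers, and isolation of the one with the (6R,7S,8R) ring is the resolution of the route.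

Step 5
Reactants: 11 tert-butyl 2-[(2R,3R,6R,7S,8R)-2,3,6,7-tetramethyl-7-(prop-2-en-1-yl)-1,4-dioxaspiro[4.5]decan-8-yl]acetate; 12 2-methylbut-2-ene
Product: 13 tert-butyl 2-[(2R,3R,6R,7S,8R)-2,3,6,7-tetramethyl-7-(3-methylbut-2-en-1-yl)-1,4-dioxaspiro[4.5]decan-8-yl]acetate
Conditions: 12 (excess), second-generation Grubbs catalyst RuCl2(=CHPh)(H2IMes)(PCy3) (3 mol %), CH2Cl2, 40 °C
Reagents that add atoms: none
Why: Olefin cross-metathesis of the monosubstituted alkene with the trisubstituted alkene in excess turns allyl into prenyl, a group that cannot be introduced directly in step 2 because prenyl organometallics add with allylic transposition.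

Step 6
Reactants: 13 tert-butyl 2-[(2R,3R,6R,7S,8R)-2,3,6,7-tetramethyl-7-(3-methylbut-2-en-1-yl)-1,4-dioxaspiro[4.5]decan-8-yl]acetate
Product: 14 2-[(2R,3R,6R,7S,8R)-2,3,6,7-tetramethyl-7-(3-methylbut-2-en-1-yl)-1,4-dioxaspiro[4.5]decan-8-yl]acetaldehyde
Conditions: i-Bu2AlH (1.1 equiv), CH2Cl2, −78 °C; aq. KNaC4H4O6
Reagents that add atoms: none
Why: Partial ester reduction: at −78 °C the tetrahedral aluminium hemiacetal persists and gives the aldehyde on work-up; ketal and alkene are inert.

Step 7
Reactants: 14 2-[(2R,3R,6R,7S,8R)-2,3,6,7-tetramethyl-7-(3-methylbut-2-en-1-yl)-1,4-dioxaspiro[4.5]decan-8-yl]acetaldehyde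
Product: 15 (4R,5S,7R,8S,10R)-8-hydroxyeremophil-11-en-3-one (2R,3R)-butane-2,3-diyl ketal
Conditions: Me2AlCl (1.5 equiv), CH2Cl2, −78 → −40 °C; cold dilute HCl
Reagents that add atoms: none
Why: Me2AlCl binds the aldehyde oxygen; C7 of the trisubstituted alkene attacks C8 while a hydrogen of a C11 methyl group passes to oxygen through a six-membered array, and the aluminium alkoxide then loses methane, so no free proton is left to open the ketal or isomerise the new 1,1-disubstituted alkene. The closest known reaction is the Lewis-acid-promoted intramolecular carbonyl-ene cyclisation of citronellal-type aldehydes to trans-2-isopropenylcyclohexanols. Ring B closes by a 6-exo-trig attack on the aldehyde carbon with C11 left outside the ring, and since both arms are already cis on ring A only a cis-decalin can result. C8 and C7 are set together in a chair transition state in which the complexed oxygen and the developing isopropenyl group are both equatorial, which should give the trans 7β,8α pair. Their sense relative to C5 and C10 depends on which chair of the forming cis-decalin is used: the one that keeps C15 equatorial on ring A and C14 equatorial on the new ring is favoured over the one with C15 axial and with C14 and C1 axial on the new ring, so the C4 centre set in step 3 controls C7. The step needs the aldehyde to react before the ketal is ionised and the ene pathway to win over chloride-trapping Prins pathways; low temperature, the unbranched aldehyde, the nucleophilic prenyl group and the proton-scavenging Lewis acid secure this. Only C7 has to last, because C8 is oxidised in step 13.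

Step 8
Reactants: 15 (4R,5S,7R,8S,10R)-8-hydroxyeremophil-11-en-3-one (2R,3R)-butane-2,3-diyl ketal
Product: 16 (4R,5S,7R,8S,10R)-8-hydroxyeremophil-11-en-3-one
Conditions: 1 M HCl, THF, rt
Reagents that add atoms: water, O
Why: Acid hydrolysis of the ketal; C4 becomes epimerisable, but its methyl group is equatorial in the conformer locked by the equatorial isopropenyl and hydroxyl groups, so the configuration is thermodynamically safe.

Step 9
Reactants: 16 (4R,5S,7R,8S,10R)-8-hydroxyeremophil-11-en-3-one
Product: 17 (4R,5S,7R,8S,10R)-8-[(tert-butyldimethylsilyl)oxy]eremophil-11-en-3-one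
Conditions: t-BuMe2SiCl, imidazole, DMF, rt
Reagents that add atoms: tert-butyldimethylsilyl chloride, CC(C)(C)[Si](C)(C)Cl
Why: Silyl protection of the C8 hydroxyl; without it the molecule would carry, after step 10, two secondary hydroxyl groups of similar hindrance that acylation could not tell apart.

Step 10
Reactants: 17 (4R,5S,7R,8S,10R)-8-[(tert-butyldimethylsilyl)oxy]eremophil-11-en-3-one
Product: 18 (3R,4R,5S,7R,8S,10R)-8-[(tert-butyldimethylsilyl)oxy]eremophil-11-en-3-ol
Conditions: Li, NH3 (l), THF, EtOH, −78 °C; then NH4Cl
Reagents that add atoms: none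
Why: Dissolving-metal reduction of the ketone should give the thermodynamically favoured equatorial 3α-alcohol; a hydride would have to approach C3 axially past the syn-axial C14 methyl group and would give much axial alcohol. The silyl ether and the isolated alkene are inert.

Step 11
Reactants: 18 (3R,4R,5S,7R,8S,10R)-8-[(tert-butyldimethylsilyl)oxy]eremophil-11-en-3-ol; 19 3-methylbut-2-enoyl chloride
Product: 20 (3R,4R,5S,7R,8S,10R)-8-[(tert-butyldimethylsilyl)oxy]eremophil-11-en-3-yl 3-methylbut-2-enoate
Conditions: 19, pyridine, DMAP (cat.), CH2Cl2, 0 °C → rt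
Reagents that add atoms: none
Why: Acylation of the secondary alcohol by the acid chloride with pyridine as a weak base, which avoids deconjugation of the senecioyl group.

Step 12
Reactants: 20 (3R,4R,5S,7R,8S,10R)-8-[(tert-butyldimethylsilyl)oxy]eremophil-11-en-3-yl 3-methylbut-2-enoate
Product: 21 (3R,4R,5S,7R,8S,10R)-8-hydroxyeremophil-11-en-3-yl 3-methylbut-2-enoate
Conditions: HF·pyridine, THF, 0 °C → rt
Reagents that add atoms: none
Why: Fluoride cleavage of the silyl ether under non-basic conditions that leave the enoate untouched.

Step 13
Reactants: 21 (3R,4R,5S,7R,8S,10R)-8-hydroxyeremophil-11-en-3-yl 3-methylbut-2-enoate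
Product: 22 (3R,4R,5S,7R,10R)-8-oxoeremophil-11-en-3-yl 3-methylbut-2-enoate
Conditions: Dess–Martin periodinane, NaHCO3, CH2Cl2, 0 °C → rt
Reagents that add atoms: none
Why: Dess–Martin oxidation under buffered conditions should give the C8 ketone without moving the isopropenyl double bond into conjugation; the C7 substituent stays equatorial, held by the fixed equatorial groups on ring A.

Step 14
Reactants: 22 (3R,4R,5S,7R,10R)-8-oxoeremophil-11-en-3-yl 3-methylbut-2-enoate
Product: 24 (3R,4R,5R,7R,9R,10S)-9-hydroxy-8-oxoeremophil-11-en-3-yl 3-methylbut-2-enoate, via potassium enolate 23 (not isolated)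
Conditions: KN(SiMe3)2 (1.1 equiv), THF, −78 °C; then 2-(benzenesulfonyl)-3-phenyloxaziridine, −78 °C; aq. NH4Cl
Reagents that add atoms: 2-(benzenesulfonyl)-3-phenyloxaziridine, O=S(=O)(c1ccccc1)N1OC1c1ccccc1
Why: Kinetic deprotonation by the hindered amide should take a C9 methylene proton and not the C7 methine or the ester. The enolate is oxidised by the N-sulfonyloxaziridine (Davis hydroxylation) on the convex β face, anti to the axial C4–C5 bond, which gives the equatorial 9β-alcohol, also the thermodynamically preferred epimer.

Step 15
Reactants: 24 (3R,4R,5R,7R,9R,10S)-9-hydroxy-8-oxoeremophil-11-en-3-yl 3-methylbut-2-enoate; 25 (2Z)-2-methylbut-2-enoic acid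
Product: 27 (3R,4R,5R,7R,9R,10S)-9-{[(2Z)-2-methylbut-2-enoyl]oxy}-8-oxoeremophil-11-en-3-yl 3-methylbut-2-enoate, via mixed anhydride 26 (not isolated)
Conditions: 25, 2,4,6-trichlorobenzoyl chloride, Et3N, toluene, rt; then 24, 70 °C
Reagents that add atoms: none
Why: Yamaguchi-type acylation through the 2,4,6-trichlorobenzoyl mixed anhydride, run without a nucleophilic catalyst, is the established way to transfer the angeloyl group with its Z geometry intact; the hindered aroyl carbonyl directs the alcohol to the angeloyl carbonyl.

## Compound list

1 | 3-ethoxycyclohex-2-en-1-one | CCOC1=CC(=O)CCC1 | starting material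
2 | tert-butyl bromoacetate | CC(C)(C)OC(=O)CBr | starting material
3 | lithium 5-ethoxycyclohexa-1,5-dien-1-olate (α′-enolate of 1) | [Li+].CCOC1=CC([O-])=CCC1 | intermediate (not isolated)
4 | tert-butyl 2-(4-ethoxy-2-oxocyclohex-3-en-1-yl)acetate, racemic, (1R) enantiomer drawn | CCOC1=CC(=O)[C@@H](CC(=O)OC(C)(C)C)CC1 | intermediate
5 | allylmagnesium bromide | C=CC[Mg]Br | starting material
6 | tert-butyl 2-[4-ethoxy-2-hydroxy-2-(prop-2-en-1-yl)cyclohex-3-en-1-yl]acetate, present as its bromomagnesium alkoxide, mixture of carbinol epimers, racemic | CCOC1=CC(O)(CC=C)[C@@H](CC(=O)OC(C)(C)C)CC1 | intermediate (not isolated)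
7 | tert-butyl 2-[4-oxo-2-(prop-2-en-1-yl)cyclohex-2-en-1-yl]acetate, racemic, (1R) enantiomer drawn | C=CCC1=CC(=O)CC[C@@H]1CC(=O)OC(C)(C)C | intermediate
8 | lithium (3S,4R)-4-(2-tert-butoxy-2-oxoethyl)-3-methyl-3-(prop-2-en-1-yl)cyclohex-1-en-1-olate, racemic | [Li+].C=CC[C@@]1(C)[C@H](CCC([O-])=C1)CC(=O)OC(C)(C)C | intermediate (not isolated)
9 | tert-butyl 2-[(1R,2S,3R)-2,3-dimethyl-4-oxo-2-(prop-2-en-1-yl)cyclohexyl]acetate, racemic (methyl groups cis, allyl cis to the acetate arm) | C=CC[C@@]1(C)[C@H](CCC(=O)[C@@H]1C)CC(=O)OC(C)(C)C | intermediate
10 | (2R,3R)-butane-2,3-diol | C[C@@H](O)[C@@H](C)O | starting material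
11 | tert-butyl 2-[(2R,3R,6R,7S,8R)-2,3,6,7-tetramethyl-7-(prop-2-en-1-yl)-1,4-dioxaspiro[4.5]decan-8-yl]acetate | C=CC[C@@]1(C)[C@H](CCC2(O[C@H](C)[C@@H](C)O2)[C@@H]1C)CC(=O)OC(C)(C)C | intermediate
12 | 2-methylbut-2-ene | CC=C(C)C | starting material
13 | tert-butyl 2-[(2R,3R,6R,7S,8R)-2,3,6,7-tetramethyl-7-(3-methylbut-2-en-1-yl)-1,4-dioxaspiro[4.5]decan-8-yl]acetate | CC(C)=CC[C@@]1(C)[C@H](CCC2(O[C@H](C)[C@@H](C)O2)[C@@H]1C)CC(=O)OC(C)(C)C | intermediate
14 | 2-[(2R,3R,6R,7S,8R)-2,3,6,7-tetramethyl-7-(3-methylbut-2-en-1-yl)-1,4-dioxaspiro[4.5]decan-8-yl]acetaldehyde | CC(C)=CC[C@@]1(C)[C@H](CCC2(O[C@H](C)[C@@H](C)O2)[C@@H]1C)CC=O | intermediate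
15 | (4R,5S,7R,8S,10R)-8-hydroxyeremophil-11-en-3-one (2R,3R)-butane-2,3-diyl ketal (cis-decalin, 7β-isopropenyl, 8α-OH, 4β,5β-dimethyl, 10β-H) | C=C(C)[C@H]1C[C@@]2(C)[C@H](CCC3(O[C@H](C)[C@@H](C)O3)[C@@H]2C)C[C@@H]1O | intermediate
16 | (4R,5S,7R,8S,10R)-8-hydroxyeremophil-11-en-3-one | C=C(C)[C@H]1C[C@@]2(C)[C@H](CCC(=O)[C@@H]2C)C[C@@H]1O | intermediate
17 | (4R,5S,7R,8S,10R)-8-[(tert-butyldimethylsilyl)oxy]eremophil-11-en-3-one | C=C(C)[C@H]1C[C@@]2(C)[C@H](CCC(=O)[C@@H]2C)C[C@@H]1O[Si](C)(C)C(C)(C)C | intermediate
18 | (3R,4R,5S,7R,8S,10R)-8-[(tert-butyldimethylsilyl)oxy]eremophil-11-en-3-ol (3α-OH) | C=C(C)[C@H]1C[C@@]2(C)[C@H](CC[C@@H](O)[C@@H]2C)C[C@@H]1O[Si](C)(C)C(C)(C)C | intermediate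
19 | 3-methylbut-2-enoyl chloride | CC(C)=CC(=O)Cl | starting material
20 | (3R,4R,5S,7R,8S,10R)-8-[(tert-butyldimethylsilyl)oxy]eremophil-11-en-3-yl 3-methylbut-2-enoate | C=C(C)[C@H]1C[C@@]2(C)[C@H](CC[C@@H](OC(=O)C=C(C)C)[C@@H]2C)C[C@@H]1O[Si](C)(C)C(C)(C)C | intermediate
21 | (3R,4R,5S,7R,8S,10R)-8-hydroxyeremophil-11-en-3-yl 3-methylbut-2-enoate | C=C(C)[C@H]1C[C@@]2(C)[C@H](CC[C@@H](OC(=O)C=C(C)C)[C@@H]2C)C[C@@H]1O | intermediate
22 | (3R,4R,5S,7R,10R)-8-oxoeremophil-11-en-3-yl 3-methylbut-2-enoate | C=C(C)[C@H]1C[C@@]2(C)[C@H](CC[C@@H](OC(=O)C=C(C)C)[C@@H]2C)CC1=O | intermediate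
23 | potassium C8–C9 enolate of 22 | [K+].C=C(C)[C@H]1C[C@@]2(C)[C@H](CC[C@@H](OC(=O)C=C(C)C)[C@@H]2C)C=C1[O-] | intermediate (not isolated)
24 | (3R,4R,5R,7R,9R,10S)-9-hydroxy-8-oxoeremophil-11-en-3-yl 3-methylbut-2-enoate (9β-OH) | C=C(C)[C@H]1C[C@@]2(C)[C@H](CC[C@@H](OC(=O)C=C(C)C)[C@@H]2C)[C@@H](O)C1=O | intermediate
25 | (2Z)-2-methylbut-2-enoic acid (angelic acid) | C/C=C(/C)C(=O)O | starting material
26 | (2Z)-2-methylbut-2-enoic 2,4,6-trichlorobenzoic anhydride | C/C=C(/C)C(=O)OC(=O)c1c(Cl)cc(Cl)cc1Cl | intermediate (not isolated)
27 | (3R,4R,5R,7R,9R,10S)-9-{[(2Z)-2-methylbut-2-enoyl]oxy}-8-oxoeremophil-11-en-3-yl 3-methylbut-2-enoate (CNP0164025.2) | C=C(C)[C@H]1C[C@@]2(C)[C@H](CC[C@@H](OC(=O)C=C(C)C)[C@@H]2C)[C@@H](OC(=O)/C(C)=C\C)C1=O | target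

## Step count and least certain steps

Total: 15 steps. Longest linear sequence: 15 steps, from 1 to 27 (the route is linear).

Step 7 (key step). The most likely failure is insufficient discrimination between the two chair transition states, so that C7 and C8 form partly with the wrong sense relative to C5 and C10; a second danger is ionisation of the ketal by the Lewis acid. The fallback replaces kinetic by thermodynamic control of C7. It sets out from 15, obtained as a mixture with its C7/C8 isomers, which is oxidised with Dess–Martin periodinane to the C8 ketone (4R,5S,7R,10R)-eremophil-11-ene-3,8-dione 3-[(2R,3R)-butane-2,3-diyl ketal] F1 and its C7 epimer. A catalytic amount of DBU at 0 °C equilibrates C7, where the fixed equatorial C15 methyl group holds the conformer in which the 7β-isopropenyl group is equatorial; the treatment is stopped before the double bond drifts into conjugation. Reduction with Li in NH3 and EtOH then gives the equatorial 8α-alcohol, so the fallback returns at 15.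

Step 3. The most likely failure is methylation of enolate 8 on the other face (C15 trans to C14), or proton exchange leading to over-methylation or to attack of the enolate on the ester. The fallback delivers hydrogen instead of methyl last. It sets out from 2 and 5, with commercial 3-ethoxy-2-methylcyclohex-2-en-1-one F2 in place of 1. F2 is alkylated with 2 (LiN(i-Pr)2) to tert-butyl 2-(4-ethoxy-3-methyl-2-oxocyclohex-3-en-1-yl)acetate F3, which with 5 and then acid gives tert-butyl 2-[3-methyl-4-oxo-2-(prop-2-en-1-yl)cyclohex-2-en-1-yl]acetate F4. Me2CuLi with BF3·OEt2 adds to this tetrasubstituted enone, and the enolate is protonated at −78 °C. Because the last group to arrive is now a proton, the C4 configuration comes out opposite to that of the methylation, whatever face the enolate prefers, so this route should give 9 exactly when step 3 does not. It returns at 9.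

Step 4. The most likely failures are slow ketalisation of the hindered ketone by a secondary diol, erosion of C4 by acid-induced enolisation during a long reaction, or incomplete chromatographic separation of the diastereomeric ketals. The fallback uses an achiral ketal and resolves after the ring closure. It sets out from 9, which with 1,2-bis(trimethylsilyloxy)ethane and catalytic Me3SiOTf at −78 °C gives the racemic dioxolane tert-butyl 2-[6,7-dimethyl-7-(prop-2-en-1-yl)-1,4-dioxaspiro[4.5]decan-8-yl]acetate F5. The conditions of steps 5 to 7 then lead to the prenyl ester F6, the aldehyde F7 and the racemic alcohol 8-hydroxyeremophil-11-en-3-one ethane-1,2-diyl ketal F8. Lipase-catalysed acetylation (lipase from Burkholderia cepacia, vinyl acetate, t-BuOMe), run past half conversion, should acylate the (8R) enantiomer, in line with the usual preference of lipases for the secondary alcohol whose larger substituent lies on that side. This gives the acetate F9 and leaves the (8S) enantiomer of F8, whose hydrolysis with 1 M HCl returns the route at 16.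

Step 14. The most likely failure is loss of regiocontrol in the deprotonation (the allylic C7 methine or the γ-position of the senecioate), leading to hydroxylation at C7 or conjugation of the isopropenyl group. The fallback uses an enamine instead of a metal enolate. It sets out from 22, which with nitrosobenzene and L-proline in DMSO should form the enamine only towards the less substituted C9, and the catalyst delivers oxygen to give the 9R anilinooxy ketone (3R,4R,5R,7R,9R,10S)-8-oxo-9-[(phenylamino)oxy]eremophil-11-en-3-yl 3-methylbut-2-enoate F10. CuSO4 in MeOH cleaves the N–O bond and returns the route at 24.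

Step 15. The most likely failure is isomerisation of the angeloyl group to the tigloyl group during activation, or heat- and base-induced drift of the isopropenyl double bond or of the α-acyloxy ketone. The fallback builds the Z double bond on the ester instead of transferring it. It sets out from 24, which is esterified (DCC, DMAP, 0 °C) with 2-[bis(2,2,2-trifluoroethoxy)phosphoryl]propanoic acid to the phosphonate (3R,4R,5R,7R,9R,10S)-9-({2-[bis(2,2,2-trifluoroethoxy)phosphoryl]propanoyl}oxy)-8-oxoeremophil-11-en-3-yl 3-methylbut-2-enoate F11. A Still–Gennari olefination with acetaldehyde (KN(SiMe3)2, 18-crown-6, THF, −78 °C) then forms the (Z)-2-methylbut-2-enoate and returns the route at 27.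

## Further compounds

F1 | step 7 | (4R,5S,7R,10R)-eremophil-11-ene-3,8-dione 3-[(2R,3R)-butane-2,3-diyl ketal] | C=C(C)[C@H]1C[C@@]2(C)[C@H](CCC3(O[C@H](C)[C@@H](C)O3)[C@@H]2C)CC1=O
F2 | step 3 | 3-ethoxy-2-methylcyclohex-2-en-1-one (commercial) | CCOC1=C(C)C(=O)CCC1
F3 | step 3 | tert-butyl 2-(4-ethoxy-3-methyl-2-oxocyclohex-3-en-1-yl)acetate, racemic, (1R) drawn | CCOC1=C(C)C(=O)[C@@H](CC(=O)OC(C)(C)C)CC1
F4 | step 3 | tert-butyl 2-[3-methyl-4-oxo-2-(prop-2-en-1-yl)cyclohex-2-en-1-yl]acetate, racemic, (1R) drawn | C=CCC1=C(C)C(=O)CC[C@@H]1CC(=O)OC(C)(C)C
F5 | step 4 | tert-butyl 2-[(6R,7S,8R)-6,7-dimethyl-7-(prop-2-en-1-yl)-1,4-dioxaspiro[4.5]decan-8-yl]acetate, racemic | C=CC[C@@]1(C)[C@H](CCC2(OCCO2)[C@@H]1C)CC(=O)OC(C)(C)C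
F6 | step 4 | tert-butyl 2-[(6R,7S,8R)-6,7-dimethyl-7-(3-methylbut-2-en-1-yl)-1,4-dioxaspiro[4.5]decan-8-yl]acetate, racemic | CC(C)=CC[C@@]1(C)[C@H](CCC2(OCCO2)[C@@H]1C)CC(=O)OC(C)(C)C
F7 | step 4 | 2-[(6R,7S,8R)-6,7-dimethyl-7-(3-methylbut-2-en-1-yl)-1,4-dioxaspiro[4.5]decan-8-yl]acetaldehyde, racemic | CC(C)=CC[C@@]1(C)[C@H](CCC2(OCCO2)[C@@H]1C)CC=O
F8 | step 4 | (4R,5S,7R,8S,10R)-8-hydroxyeremophil-11-en-3-one ethane-1,2-diyl ketal, racemic; the enantiomer drawn is the one left by the lipase | C=C(C)[C@H]1C[C@@]2(C)[C@H](CCC3(OCCO3)[C@@H]2C)C[C@@H]1O
F9 | step 4 | (4S,5R,7S,8R,10S)-3,3-(ethane-1,2-diyldioxy)eremophil-11-en-8-yl acetate (from the unwanted enantiomer) | C=C(C)[C@@H]1C[C@]2(C)[C@@H](CCC3(OCCO3)[C@H]2C)C[C@H]1OC(C)=O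
F10 | step 14 | (3R,4R,5R,7R,9R,10S)-8-oxo-9-[(phenylamino)oxy]eremophil-11-en-3-yl 3-methylbut-2-enoate | C=C(C)[C@H]1C[C@@]2(C)[C@H](CC[C@@H](OC(=O)C=C(C)C)[C@@H]2C)[C@@H](ONc3ccccc3)C1=O
F11 | step 15 | (3R,4R,5R,7R,9R,10S)-9-({2-[bis(2,2,2-trifluoroethoxy)phosphoryl]propanoyl}oxy)-8-oxoeremophil-11-en-3-yl 3-methylbut-2-enoate (mixture at the phosphonate carbon) | C=C(C)[C@H]1C[C@@]2(C)[C@H](CC[C@@H](OC(=O)C=C(C)C)[C@@H]2C)[C@@H](OC(=O)C(C)P(=O)(OCC(F)(F)F)OCC(F)(F)F)C1=O
A1 | alternative 1 | (7Z)-9-[(tert-butyldimethylsilyl)oxy]-8-[(4-methoxybenzyl)oxy]-2-methyldeca-1,7,9-trien-3-one | C=C(C)C(=O)CCC/C=C(\OCc1ccc(OC)cc1)C(=C)O[Si](C)(C)C(C)(C)C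
A2 | alternative 1 | cis-fused 5-methyloctalin-4-one with C8 silyl enol ether and C9 PMB ether (target numbering) | C1C[C@@]2(C)[C@H](CCCC2=O)C(OCc3ccc(OC)cc3)=C1O[Si](C)(C)C(C)(C)C
A3 | alternative 2 | 3,3-dimethoxy-5,6-dimethyl-2-vinylbicyclo[2.2.2]oct-5-en-2-ol, vinyl syn to the C5=C6 bridge | C=C[C@@]1(O)[C@H]2C(C)=C(C)[C@H](CC2)C1(OC)OC
A4 | alternative 2 | cis-fused 9,9-dimethoxy-4,5-dimethyloctal-3-en-8-one (target numbering) | C1C[C@@]2(C)[C@H](CCC=C2C)C(OC)(OC)C1=O
A5 | alternative 3 | 2-methoxy-5-methylcyclohexa-2,5-diene-1,4-dione | COC1=CC(=O)C(C)=CC1=O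
A6 | alternative 3 | (Z)-tert-butyldimethyl(penta-1,3-dien-3-yloxy)silane | C=C/C(O[Si](C)(C)C(C)(C)C)=C/C
A7 | alternative 3 | cis-fused endo adduct with C3 silyl enol ether, C6 and C9 ketones and C8 methoxy enone (C4 methyl epimeric; target numbering) | COC1=CC(=O)[C@@]2(C)[C@H](CC=C(O[Si](C)(C)C(C)(C)C)[C@H]2C)C1=O
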